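**Plan**

1. Numbering used: 3,7-dioxabicyclo[3.3.0]octane, with ring A = O7–C8–C1(OH)–C5–C6(aryl) and ring B = C1–C2(aryl)–O3–C4–C5. The retrosynthesis cuts O3–C4 of ring B first (ether closure), then O7–C6 and C1–C5 of ring A in one stroke, then C1–C2 of the ketone partner.
2. Enabling feature: in ring A the tertiary carbinol C1 lies β to C4 through C5 (aldol retron) and O7 lies β to C4 through C6 (oxa-Michael retron). Ring A is therefore the [3+2] adduct of the α-hydroxy ketone O7–C8–C1(=O)–C2 and the enal C6=C5–C4H=O.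
3. Forward: three steps from 3,4-dimethoxybenzaldehyde give a racemic O-silyl hydroxy ketone; one amine-catalysed oxa-Michael/aldol cascade with 3,4-dimethoxycinnamaldehyde builds ring A; ring B is closed last by an intramolecular Williamson reaction.
4. Stereochemistry: C6 comes from the (R)-diarylprolinol silyl ether catalyst, C5 and C1 from the cascade (the three carbon arms of ring A mutually trans), and C2 from matched selection of the (S)-ketone out of the racemate (kinetic, dynamic where the ketone enolises).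
5. Ring fusion: the C2 arm on C1 and the C4 arm on C5 are trans on ring A, so the final irreversible SN2 closure can only give the trans-fused bicycle.

Key step: step 4

Remark: the SMILES has C1–OH and C5–H on opposite faces (1S,5S), that is a trans-fused, strained and acid-labile bicycle; the route therefore avoids any equilibrating (cationic) ring closure.

Abbreviations: TBS = tert-butyldimethylsilyl, Ts = p-toluenesulfonyl, NMO = N-methylmorpholine N-oxide.

**Route**

Step 1
Reactants: 1 3,4-dimethoxybenzaldehyde; 2 ethyl vinyl ether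
Product: 4 rac-1-(3,4-dimethoxyphenyl)-2-ethoxyprop-2-en-1-ol, via 1-ethoxyvinyllithium 3 (not isolated)
Conditions: 2 (3 equiv), t-BuLi, THF, −78 to 0 °C; then 1, −78 °C; H2O quench
Reagents that add atoms: none
Why: α-Lithiation of the vinyl ether gives an acyl anion equivalent that adds 1,2 to the aldehyde (masked hydroxyacetyl addition); the carbinol centre is formed racemic on purpose because step 4 selects one enantiomer.

Step 2
Reactants: 4 rac-1-(3,4-dimethoxyphenyl)-2-ethoxyprop-2-en-1-ol
Product: 5 rac-tert-butyl{[1-(3,4-dimethoxyphenyl)-2-ethoxyprop-2-en-1-yl]oxy}dimethylsilane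
Conditions: TBSCl, imidazole, DMF, 23 °C
Reagents that add atoms: tert-butyldimethylsilyl chloride, CC(C)(C)[Si](C)(C)Cl
Why: Silylation of a secondary alcohol under basic conditions leaves the acid-labile enol ether intact and forms no stereocentre.

Step 3
Reactants: 5 rac-tert-butyl{[1-(3,4-dimethoxyphenyl)-2-ethoxyprop-2-en-1-yl]oxy}dimethylsilane
Product: 7 rac-1-[(tert-butyldimethylsilyl)oxy]-1-(3,4-dimethoxyphenyl)-3-hydroxypropan-2-one, via hemiketal diol 6 (not isolated)
Conditions: OsO4 (2 mol%), NMO, acetone/H2O, 0 to 23 °C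
Reagents that add atoms: N-methylmorpholine N-oxide, C[N+]1([O-])CCOCC1; water, O
Why: Catalytic osmium tetroxide dihydroxylation of the electron-rich enol ether gives a hemiketal that expels ethanol, so the ketone and its hydroxymethyl group arise at the right oxidation level without an alcohol oxidation; the transient hemiketal centre is lost and no stereocentre is set.

Step 4
Reactants: 7 rac-1-[(tert-butyldimethylsilyl)oxy]-1-(3,4-dimethoxyphenyl)-3-hydroxypropan-2-one; 8 (E)-3-(3,4-dimethoxyphenyl)prop-2-enal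
Product: 10 (3S,4S,5R)-3-{(S)-[(tert-butyldimethylsilyl)oxy](3,4-dimethoxyphenyl)methyl}-5-(3,4-dimethoxyphenyl)-4-(hydroxymethyl)oxolan-3-ol, via cascade aldehyde 9 (not isolated)
Conditions: 8 (1 equiv), 7 (3 equiv), (R)-2-[diphenyl(trimethylsilyloxy)methyl]pyrrolidine (20 mol%), PhCO2H (20 mol%), CHCl3, 23 °C; then MeOH, NaBH4, 0 °C
Reagents that add atoms: none
Why: The catalyst condenses with 8 to an E-iminium ion whose one face is shielded by the CPh2(OSiMe3) group, the primary hydroxyl of 7 adds to the β-carbon from the open face (oxa-Michael, O7–C6), and the enamine so formed attacks the ketone carbon (intramolecular aldol, C5–C1) before hydrolysis releases 9 and the catalyst; NaBH4 then traps 9 as 10. The closest known reaction type is the secondary-amine-catalysed oxa-Michael/aldol domino of α-hydroxy ketones (dihydroxyacetone) with enals and its thia-Michael/aldol counterpart. Ring A is the only ring closed, by a 5-exo-trig (enolexo) aldol addition. C6 (R) is set by the catalyst, C5 by the enamine geometry and by equilibration of the formyl-bearing centre to the arrangement trans to the C6 aryl group, and C1 by the closing transition state, in which the bulky silyloxybenzyl arm stays away from the iminium arm on C5 so that the new hydroxyl ends cis to that arm. C2 is selected, not made: for (S)-7 the ketone face demanded by the ring is also the Felkin–Anh (polar) face with the C–OSi bond anti to the incoming carbon, so (S)-7 should close fast while the adduct of (R)-7 reverts by retro-oxa-Michael, and any enolisation of 7 at its benzylic α-carbon makes the selection dynamic. The step needs addition of the primary and not the benzylic oxygen and needs the aldol adduct not to lactolise to a cis-fused bicycle: the silyl ether on the benzylic oxygen secures both and leaves the C2 arm and the C4 arm trans on ring A, as the trans ring fusion requires.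

Step 5
Reactants: 10 (3S,4S,5R)-3-{(S)-[(tert-butyldimethylsilyl)oxy](3,4-dimethoxyphenyl)methyl}-5-(3,4-dimethoxyphenyl)-4-(hydroxymethyl)oxolan-3-ol
Product: 11 [(2R,3S,4S)-4-{(S)-[(tert-butyldimethylsilyl)oxy](3,4-dimethoxyphenyl)methyl}-2-(3,4-dimethoxyphenyl)-4-hydroxyoxolan-3-yl]methyl 4-methylbenzenesulfonate
Conditions: TsCl, pyridine, 4-(dimethylamino)pyridine (cat.), CH2Cl2, 0 °C
Reagents that add atoms: p-toluenesulfonyl chloride, Cc1ccc(S(=O)(=O)Cl)cc1
Why: Sulfonylation of the primary hydroxyl (the tertiary one should not react under these conditions) turns C4 into the electrophile; no stereocentre is touched.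

Step 6
Reactants: 11 [(2R,3S,4S)-4-{(S)-[(tert-butyldimethylsilyl)oxy](3,4-dimethoxyphenyl)methyl}-2-(3,4-dimethoxyphenyl)-4-hydroxyoxolan-3-yl]methyl 4-methylbenzenesulfonate
Product: 13 (1S,2S,5S,6R)-2,6-bis(3,4-dimethoxyphenyl)-3,7-dioxabicyclo[3.3.0]octan-1-ol, via tetrabutylammonium alkoxide 12 (not isolated)
Conditions: Bu4NF, THF, 0 to 40 °C
Reagents that add atoms: none
Why: Fluoride cleaves the benzylic silyl ether and the alkoxide displaces the primary tosylate (5-exo-tet intramolecular Williamson etherification, SN2 at the non-stereogenic C4), an irreversible closure that gives the trans ring fusion already fixed by the trans arms on C1 and C5; no stereocentre is formed or inverted.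

**Compound list**

1 | 3,4-dimethoxybenzaldehyde | COc1ccc(C=O)cc1OC | starting material
2 | ethyl vinyl ether | C=COCC | starting material
3 | 1-ethoxyvinyllithium | [Li]C(=C)OCC | intermediate
4 | rac-1-(3,4-dimethoxyphenyl)-2-ethoxyprop-2-en-1-ol (racemic) | COc1ccc(C(O)C(=C)OCC)cc1OC | intermediate
5 | rac-tert-butyl{[1-(3,4-dimethoxyphenyl)-2-ethoxyprop-2-en-1-yl]oxy}dimethylsilane (racemic) | COc1ccc(C(O[Si](C)(C)C(C)(C)C)C(=C)OCC)cc1OC | intermediate
6 | 3-[(tert-butyldimethylsilyl)oxy]-3-(3,4-dimethoxyphenyl)-2-ethoxypropane-1,2-diol (hemiketal, mixture of isomers) | COc1ccc(C(O[Si](C)(C)C(C)(C)C)C(O)(OCC)CO)cc1OC | intermediate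
7 | rac-1-[(tert-butyldimethylsilyl)oxy]-1-(3,4-dimethoxyphenyl)-3-hydroxypropan-2-one (racemic) | COc1ccc(C(O[Si](C)(C)C(C)(C)C)C(=O)CO)cc1OC | intermediate
8 | (E)-3-(3,4-dimethoxyphenyl)prop-2-enal | COc1ccc(/C=C/C=O)cc1OC | starting material
9 | (2R,3S,4S)-4-{(S)-[(tert-butyldimethylsilyl)oxy](3,4-dimethoxyphenyl)methyl}-2-(3,4-dimethoxyphenyl)-4-hydroxyoxolane-3-carbaldehyde | COc1ccc([C@@H]2OC[C@](O)([C@H](c3ccc(OC)c(OC)c3)O[Si](C)(C)C(C)(C)C)[C@H]2C=O)cc1OC | intermediate
10 | (3S,4S,5R)-3-{(S)-[(tert-butyldimethylsilyl)oxy](3,4-dimethoxyphenyl)methyl}-5-(3,4-dimethoxyphenyl)-4-(hydroxymethyl)oxolan-3-ol | COc1ccc([C@@H]2OC[C@](O)([C@H](c3ccc(OC)c(OC)c3)O[Si](C)(C)C(C)(C)C)[C@H]2CO)cc1OC | intermediate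
11 | [(2R,3S,4S)-4-{(S)-[(tert-butyldimethylsilyl)oxy](3,4-dimethoxyphenyl)methyl}-2-(3,4-dimethoxyphenyl)-4-hydroxyoxolan-3-yl]methyl 4-methylbenzenesulfonate | COc1ccc([C@@H]2OC[C@](O)([C@H](c3ccc(OC)c(OC)c3)O[Si](C)(C)C(C)(C)C)[C@H]2COS(=O)(=O)c4ccc(C)cc4)cc1OC | intermediate
12 | tetrabutylammonium (S)-(3,4-dimethoxyphenyl)[(3S,4S,5R)-5-(3,4-dimethoxyphenyl)-3-hydroxy-4-(tosyloxymethyl)oxolan-3-yl]methanolate | COc1ccc([C@@H]2OC[C@](O)([C@H](c3ccc(OC)c(OC)c3)[O-])[C@H]2COS(=O)(=O)c4ccc(C)cc4)cc1OC.CCCC[N+](CCCC)(CCCC)CCCC | intermediate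
13 | (1S,2S,5S,6R)-2,6-bis(3,4-dimethoxyphenyl)-3,7-dioxabicyclo[3.3.0]octan-1-ol (trans-fused) | COc1ccc([C@@H]2OC[C@]3(O)[C@H](c4ccc(OC)c(OC)c4)OC[C@@H]23)cc1OC | target

**Step count**

Total steps: 6. Longest linear sequence: 6 steps (1 and 2 to 13; 8 enters at step 4).

**Steps most likely to fail**

1. Step 4. The ring-closing aldol may discriminate too little between the two enantiomers of 7, and the oxa-Michael addition to this electron-rich enal may revert faster than the ring closes; both would erode the configuration at C2 and the conversion. The fallback sets out from 1 and comes back at 10, and replaces the in-flask selection by a ketone that is resolved beforehand. Addition of CH2=CHMgBr to 1 gives rac-1-(3,4-dimethoxyphenyl)prop-2-en-1-ol F1. Sharpless kinetic resolution (Ti(OiPr)4, D-(−)-diisopropyl tartrate, t-BuOOH, 4 Å sieves, CH2Cl2, −20 °C) should leave (R)-1-(3,4-dimethoxyphenyl)prop-2-en-1-ol F2 while the (S)-alcohol is consumed as (R)-(3,4-dimethoxyphenyl)[(S)-oxiran-2-yl]methanol F3. Silylation (TBSCl, imidazole) gives (R)-tert-butyl{[1-(3,4-dimethoxyphenyl)prop-2-en-1-yl]oxy}dimethylsilane F4. Dihydroxylation (OsO4 cat., NMO) gives (3S)-3-[(tert-butyldimethylsilyl)oxy]-3-(3,4-dimethoxyphenyl)propane-1,2-diol F5 as both C2 epimers. Chemoselective oxidation of the secondary hydroxyl of this vicinal diol with [(2,9-dimethyl-1,10-phenanthroline)Pd(OAc)]2(OTf)2 and benzoquinone gives (S)-1-[(tert-butyldimethylsilyl)oxy]-1-(3,4-dimethoxyphenyl)-3-hydroxypropan-2-one F6. F6 (1.2 equiv) then takes the place of racemic 7 under the conditions of step 4 and should give 10.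

2. Step 6. The strained trans closure may be outrun by attack of the neighbouring tertiary alkoxide on the tosylate (four-membered ether), by elimination, or by fluoride substitution. The fallback sets out from 11 and comes back at 13, and replaces the free alkoxide by a tin template that ties up the tertiary oxygen. HF·pyridine (THF, 0 °C) removes the silyl group to give [(2R,3S,4S)-2-(3,4-dimethoxyphenyl)-4-[(S)-(3,4-dimethoxyphenyl)(hydroxy)methyl]-4-hydroxyoxolan-3-yl]methyl 4-methylbenzenesulfonate F7. Bu2SnO (toluene, reflux, azeotropic removal of water) joins the tertiary and the benzylic oxygen in the dibutylstannylene acetal of F7, F8, in which the less hindered benzylic oxygen is the reactive one. CsF in DMF at 40 °C should then trigger O-alkylation by the primary tosylate and give 13 after aqueous work-up.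

3. Step 3. Hydrolysis of the acid-labile enol ether to the methyl ketone may compete with osmylation, and the silyl group may shift to the new primary hydroxyl. The fallback sets out from 5 and comes back at 7, and makes the hydrolysis product the substrate. Pyridinium p-toluenesulfonate in wet acetone converts 5 on purpose into rac-3-[(tert-butyldimethylsilyl)oxy]-3-(3,4-dimethoxyphenyl)propan-2-one F9. LiN(iPr)2 and then Me3SiCl (THF, −78 °C) give the less substituted enol ether rac-3-[(tert-butyldimethylsilyl)oxy]-3-(3,4-dimethoxyphenyl)-2-[(trimethylsilyl)oxy]prop-1-ene F10. Rubottom oxidation (mCPBA, NaHCO3, CH2Cl2, 0 °C) gives rac-1-[(tert-butyldimethylsilyl)oxy]-1-(3,4-dimethoxyphenyl)-3-[(trimethylsilyl)oxy]propan-2-one F11, and citric acid in MeOH frees 7.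

**Further compounds**

F1 | step 4 | rac-1-(3,4-dimethoxyphenyl)prop-2-en-1-ol | COc1ccc(C(O)C=C)cc1OC
F2 | step 4 | (R)-1-(3,4-dimethoxyphenyl)prop-2-en-1-ol | COc1ccc([C@H](O)C=C)cc1OC
F3 | step 4 | (R)-(3,4-dimethoxyphenyl)[(S)-oxiran-2-yl]methanol | COc1ccc([C@@H](O)[C@@H]2CO2)cc1OC
F4 | step 4 | (R)-tert-butyl{[1-(3,4-dimethoxyphenyl)prop-2-en-1-yl]oxy}dimethylsilane | COc1ccc([C@H](O[Si](C)(C)C(C)(C)C)C=C)cc1OC
F5 | step 4 | (3S)-3-[(tert-butyldimethylsilyl)oxy]-3-(3,4-dimethoxyphenyl)propane-1,2-diol (both C2 epimers) | COc1ccc([C@H](O[Si](C)(C)C(C)(C)C)C(O)CO)cc1OC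
F6 | step 4 | (S)-1-[(tert-butyldimethylsilyl)oxy]-1-(3,4-dimethoxyphenyl)-3-hydroxypropan-2-one | COc1ccc([C@H](O[Si](C)(C)C(C)(C)C)C(=O)CO)cc1OC
F7 | step 6 | [(2R,3S,4S)-2-(3,4-dimethoxyphenyl)-4-[(S)-(3,4-dimethoxyphenyl)(hydroxy)methyl]-4-hydroxyoxolan-3-yl]methyl 4-methylbenzenesulfonate | COc1ccc([C@@H]2OC[C@](O)([C@H](c3ccc(OC)c(OC)c3)O)[C@H]2COS(=O)(=O)c4ccc(C)cc4)cc1OC
F8 | step 6 | dibutylstannylene acetal of F7 (2,2-dibutyl-1,3,2-dioxastannolane across the tertiary and the benzylic oxygen) | COc1ccc([C@@H]2OC[C@@]3(O[Sn](CCCC)(CCCC)O[C@H]3c5ccc(OC)c(OC)c5)[C@H]2COS(=O)(=O)c4ccc(C)cc4)cc1OC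
F9 | step 3 | rac-3-[(tert-butyldimethylsilyl)oxy]-3-(3,4-dimethoxyphenyl)propan-2-one | COc1ccc(C(O[Si](C)(C)C(C)(C)C)C(C)=O)cc1OC
F10 | step 3 | rac-3-[(tert-butyldimethylsilyl)oxy]-3-(3,4-dimethoxyphenyl)-2-[(trimethylsilyl)oxy]prop-1-ene | COc1ccc(C(O[Si](C)(C)C(C)(C)C)C(=C)O[Si](C)(C)C)cc1OC
F11 | step 3 | rac-1-[(tert-butyldimethylsilyl)oxy]-1-(3,4-dimethoxyphenyl)-3-[(trimethylsilyl)oxy]propan-2-one | COc1ccc(C(O[Si](C)(C)C(C)(C)C)C(=O)CO[Si](C)(C)C)cc1OC
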